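## Plan

1. Numbering: flavanone numbering is used throughout. Ring A is C4a–C8a, ring B is C1'–C6', and ring C is O1, C2, C3, C4, C4a, C8a. Retrosynthesis: the 4'-OH is masked as a benzyl ether. Ring C is then cut at C2–C3, which gives an open aryl benzyl ether with a diazoacetyl group on ring A. The diazo nitrogen, the O1–C2 ether bond and the ring A–acetyl bond are cut last.
2. Forward: ring A is acetylated, and rings A and B are joined through O1–C2. The methyl ketone is raised to the diazoketone, ring C closes last by carbene C–H insertion, and hydrogenolysis frees the 4'-OH.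
3. Enabling feature: C2 is both the ether carbon of O1 and the benzylic carbon of ring B, whose 4'-oxygen is para to it. Ring A holds O1 and the C4 carbonyl ortho to each other. A carbene at C3 therefore finds a doubly activated C–H bond at six-atom distance and only the hydrogen-free O1 at five-atom distance.
4. Stereochemistry: C2 is the only stereocenter. It is set in the ring closure by catalyst-controlled choice between the two enantiotopic benzylic hydrogens, with retention. Everything afterwards is neutral, so the retro-oxa-Michael path to the chalcone stays closed.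

Key step: step 4

Assumption: the sense of induction of Rh2(PTTL)4 on this substrate class cannot be fixed by analogy alone. The route is written with the ligand enantiomer that gives (2S)-9, chosen by a configuration check on the cyclised product.

## Route

Step 1
Reactants: 1 3,4,5-trimethoxyphenol
Product: 2 1-(2-hydroxy-4,5,6-trimethoxyphenyl)ethan-1-one
Conditions: AcOH, BF3·OEt2, 85 °C; then H2O
Reagents that add atoms: acetic acid, CC(=O)O
Why: Friedel–Crafts acylation of this very electron-rich phenol can only occur at one of its two equivalent free positions, both ortho to the OH group, and the hydrogen-bonded, deactivating acetyl group should stop a second acylation; no stereocenter is formed.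

Step 2
Reactants: 2 1-(2-hydroxy-4,5,6-trimethoxyphenyl)ethan-1-one; 3 [4-(benzyloxy)-3-methoxyphenyl]methanol
Product: 4 1-(2-{[4-(benzyloxy)-3-methoxyphenyl]methoxy}-4,5,6-trimethoxyphenyl)ethan-1-one
Conditions: PPh3, DIAD, THF, 0 °C to rt
Reagents that add atoms: none
Why: Mitsunobu etherification joins the acidic, chelated phenol OH of 2 to the primary benzylic carbon of 3 (the future O1–C2 bond) under neutral conditions that leave the ketone, the methyl ethers and the O-benzyl group untouched; no stereocenter is formed.

Step 3
Reactants: 4 1-(2-{[4-(benzyloxy)-3-methoxyphenyl]methoxy}-4,5,6-trimethoxyphenyl)ethan-1-one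
Product: 7 1-(2-{[4-(benzyloxy)-3-methoxyphenyl]methoxy}-4,5,6-trimethoxyphenyl)-2-diazoethan-1-one, via lithium enolate 5 (not isolated), via trifluoroacetyl diketone 6 (not isolated)
Conditions: LiN(SiMe3)2, THF, −78 °C; CF3CO2CH2CF3, −78 °C; cold dilute aq. HCl, crude 6 taken on at once; MsN3, Et3N, H2O (1 equiv), MeCN, rt
Reagents that add atoms: lithium bis(trimethylsilyl)amide, [Li+].C[Si](C)(C)[N-][Si](C)(C)C (Li of 5 only); 2,2,2-trifluoroethyl trifluoroacetate, O=C(OCC(F)(F)F)C(F)(F)F (CF3CO group of 6 only); methanesulfonyl azide, CS(=O)(=O)N=[N+]=[N-] (N2 of 7)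
Why: Deacylative Regitz diazo transfer: the only enolisable position (the acetyl CH3) is lithiated and C-trifluoroacetylated so that the CH2 group of 6 is acidic enough for Et3N, the sulfonyl azide then delivers N2, and the trifluoroacetyl helper leaves as its N-sulfonyl amide, all without strong acid or heat that could harm the two benzylic ethers or the diazoketone.

Step 4
Reactants: 7 1-(2-{[4-(benzyloxy)-3-methoxyphenyl]methoxy}-4,5,6-trimethoxyphenyl)-2-diazoethan-1-one
Product: 9 (2S)-2-[4-(benzyloxy)-3-methoxyphenyl]-5,6,7-trimethoxy-2,3-dihydro-4H-chromen-4-one, via rhodium carbene 8 (not isolated)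
Conditions: Rh2(PTTL)4 {dirhodium tetrakis[N-phthaloyl-tert-leucinate]} (1 mol %, antipode giving the 2S configuration), toluene, 4 Å MS, 0 °C, slow addition of 7 by syringe pump, high dilution
Reagents that add atoms: none
Why: Rh2(PTTL)4 takes up the diazo carbon of 7 at an axial site and expels N2 to give the electrophilic carbene 8, whose carbene carbon (the future C3) inserts into one C–H bond of the O1–CH2–ring B group through a concerted but asynchronous three-centre transition state with hydride-transfer character, so that C2–C3 and C3–H form in one event and the catalyst is released. The closest known reaction type is the dirhodium tetracarboxylate catalysed intramolecular C–H insertion of 2-alkoxyaryl diazoketones next to the ether oxygen to give chroman-4-ones, together with the enantioselective insertion of rhodium carbenes into the benzylic C–H bonds of aryl benzyl ethers under N-phthaloyl amino acid ligands. Ring C closes in the 1,6-insertion mode through a six-membered chair-like array with ring B pseudo-equatorial; the usually preferred 1,5-mode is shut off because atom 5 of the chain is O1, which bears no hydrogen. C2 is controlled by the catalyst alone: the four N-phthaloyl-tert-leucinate ligands of the chosen enantiomer wall in the carbene so that only the pro-S hydrogen of the prochiral CH2 group is presented to it, and since insertion goes with retention, replacement of that hydrogen by C3 gives 2S. The step needs site selectivity over the equidistant 5-OCH3 group and chemoselectivity over attack of the carbene on the lone pair of O1 (five-membered oxonium ylide, then [1,2]-benzyl shift to a 2-benzylbenzofuran-3-one); the first is secured because the partial positive charge at C2 is carried by O1 and by the para-benzyloxy group of ring B, which makes this secondary C–H bond far more hydridic than a methyl C–H bond, and the second because O1 is a weak donor (its lone pair is shared with the acyl-bearing ring A) and ylide formation is reversible on carboxylate-bridged divalent rhodium. Slow addition at high dilution in a dry, acid-free medium holds back carbene dimerisation, O–H insertion into water, and proton-induced loss of N2 with closure to a benzofuranone.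

Step 5
Reactants: 9 (2S)-2-[4-(benzyloxy)-3-methoxyphenyl]-5,6,7-trimethoxy-2,3-dihydro-4H-chromen-4-one
Product: 10 agecorynin E, (2S)-2-(4-hydroxy-3-methoxyphenyl)-5,6,7-trimethoxy-2,3-dihydro-4H-chromen-4-one
Conditions: H2 (1 atm), 10% Pd/C, EtOAc, rt, stopped at full conversion of 9
Reagents that add atoms: none
Why: Catalytic hydrogenolysis should take the unhindered primary O-benzyl ether well before the secondary, ring-bound C2–O1 bond or the electron-rich aryl ketone, and the neutral aprotic medium keeps shut the base- or acid-induced retro-oxa-Michael opening to the chalcone, so C2 stays 2S.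

## Compound list

1 | 3,4,5-trimethoxyphenol | COc1cc(O)cc(OC)c1OC | starting material
2 | 1-(2-hydroxy-4,5,6-trimethoxyphenyl)ethan-1-one | CC(=O)c1c(O)cc(OC)c(OC)c1OC | intermediate
3 | [4-(benzyloxy)-3-methoxyphenyl]methanol (O-benzylvanillyl alcohol) | COc1cc(CO)ccc1OCc1ccccc1 | starting material
4 | 1-(2-{[4-(benzyloxy)-3-methoxyphenyl]methoxy}-4,5,6-trimethoxyphenyl)ethan-1-one | COc1cc(COc2cc(OC)c(OC)c(OC)c2C(C)=O)ccc1OCc1ccccc1 | intermediate
5 | lithium enolate of 4 | COc1cc(COc2cc(OC)c(OC)c(OC)c2C(=C)[O-])ccc1OCc1ccccc1.[Li+] | intermediate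
6 | 1-(2-{[4-(benzyloxy)-3-methoxyphenyl]methoxy}-4,5,6-trimethoxyphenyl)-4,4,4-trifluorobutane-1,3-dione | COc1cc(COc2cc(OC)c(OC)c(OC)c2C(=O)CC(=O)C(F)(F)F)ccc1OCc1ccccc1 | intermediate
7 | 1-(2-{[4-(benzyloxy)-3-methoxyphenyl]methoxy}-4,5,6-trimethoxyphenyl)-2-diazoethan-1-one | COc1cc(COc2cc(OC)c(OC)c(OC)c2C(=O)C=[N+]=[N-])ccc1OCc1ccccc1 | intermediate
8 | rhodium carbene from 7 ([Rh] stands for the Rh2(PTTL)4 unit) | COc1cc(COc2cc(OC)c(OC)c(OC)c2C(=O)C=[Rh])ccc1OCc1ccccc1 | intermediate
9 | (2S)-2-[4-(benzyloxy)-3-methoxyphenyl]-5,6,7-trimethoxy-2,3-dihydro-4H-chromen-4-one | COc1cc([C@@H]2CC(=O)c3c(cc(OC)c(OC)c3OC)O2)ccc1OCc1ccccc1 | intermediate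
10 | agecorynin E, (2S)-2-(4-hydroxy-3-methoxyphenyl)-5,6,7-trimethoxy-2,3-dihydro-4H-chromen-4-one | COc1cc([C@@H]2CC(=O)c3c(cc(OC)c(OC)c3OC)O2)ccc1O | target

Total step count: 5. Longest linear sequence: 5 steps (1 → 2 → 4 → 7 → 9 → 10).

## Steps most likely to fail

**Step 4.** Three processes could go wrong.
- The carbene may be drained by attack on the lone pair of O1, followed by a [1,2]-benzyl shift.
- The hydride-transfer character of the insertion may go over into a full hydride shift. Closure through the enolate oxygen or loss of facial memory then becomes possible.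
- The carbene carries only hydrogen beside the acyl group. The ligand pocket may grip it poorly, so that the two enantiotopic hydrogens are not told apart well enough.

Fallback (sets out from 2, comes back at 9): the C–H insertion logic is given up, and ring B is added to a finished, flat ring C by asymmetric conjugate addition. Heating 2 with N,N-dimethylformamide dimethyl acetal should give (E)-3-(dimethylamino)-1-(2-hydroxy-4,5,6-trimethoxyphenyl)prop-2-en-1-one F1. Aqueous HCl in CH2Cl2 should close it, with loss of dimethylamine, to 5,6,7-trimethoxy-4H-chromen-4-one F2. Commercial [4-(benzyloxy)-3-methoxyphenyl]boronic acid is then added to C2. The conditions are Pd(OCOCF3)2 with the enantiomer of the tert-butyl pyridine-oxazoline ligand that leads to 2S (NH4PF6, H2O, ClCH2CH2Cl, 60 °C). This is a known way to enantioenriched flavanones and should give 9.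

**Step 3.** C-acylation of an enolate flanked by two ortho substituents may be sluggish. The trifluoroacetyl group may be cleaved before the transfer. The product may also lose nitrogen under proton catalysis on work-up or on silica.

Fallback (sets out from 4, comes back at 7): the N2 unit is brought in by nucleophilic displacement instead of diazo transfer. Enolate 5 is trapped with Me3SiCl to give {[1-(2-{[4-(benzyloxy)-3-methoxyphenyl]methoxy}-4,5,6-trimethoxyphenyl)ethenyl]oxy}trimethylsilane F3. N-Bromosuccinimide in THF at −78 °C should brominate the enol ether carbon faster than the free position of ring A. The product is 1-(2-{[4-(benzyloxy)-3-methoxyphenyl]methoxy}-4,5,6-trimethoxyphenyl)-2-bromoethan-1-one F4. N,N'-Ditosylhydrazine and DBU in THF at 0 °C then displace bromide and lose two sulfinate units (Bamford–Stevens-type elimination) to give 7.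

**Step 5.** The ring bond C2–O1 is also benzylic and is activated by the electron-rich ring B, so it may undergo hydrogenolysis in competition with the O-benzyl ether. The aryl ketone may also be reduced on prolonged contact with the catalyst.

Fallback (sets out from 2, comes back at 10): the hydrogen-labile group is replaced from the start by a fluoride-labile one, so no reductive step follows the ring closure.
- Commercial vanillin is silylated (iPr3SiCl, imidazole, DMF) to 3-methoxy-4-[(triisopropylsilyl)oxy]benzaldehyde F5.
- F5 is reduced (NaBH4, MeOH, 0 °C) to {3-methoxy-4-[(triisopropylsilyl)oxy]phenyl}methanol F6.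
- Mitsunobu coupling of F6 with 2 should give 1-[2-({3-methoxy-4-[(triisopropylsilyl)oxy]phenyl}methoxy)-4,5,6-trimethoxyphenyl]ethan-1-one F7.
- The conditions of step 3 lead through its lithium enolate F8 and the 4,4,4-trifluorobutane-1,3-dione F9 to the 2-diazoethan-1-one F10.
- The conditions of step 4 lead through the rhodium carbene F11 to (2S)-2-{3-methoxy-4-[(triisopropylsilyl)oxy]phenyl}-5,6,7-trimethoxy-2,3-dihydro-4H-chromen-4-one F12.
- Et3N·3HF in THF at rt is a weakly acidic fluoride source that never builds up the ring-opening phenoxide. It should free the phenol of F12 to give 10.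

## Further compounds

F1 | step 4 | (E)-3-(dimethylamino)-1-(2-hydroxy-4,5,6-trimethoxyphenyl)prop-2-en-1-one | CN(C)/C=C/C(=O)c1c(O)cc(OC)c(OC)c1OC
F2 | step 4 | 5,6,7-trimethoxy-4H-chromen-4-one | COc1cc2occc(=O)c2c(OC)c1OC
F3 | step 3 | {[1-(2-{[4-(benzyloxy)-3-methoxyphenyl]methoxy}-4,5,6-trimethoxyphenyl)ethenyl]oxy}trimethylsilane | COc1cc(COc2cc(OC)c(OC)c(OC)c2C(=C)O[Si](C)(C)C)ccc1OCc1ccccc1
F4 | step 3 | 1-(2-{[4-(benzyloxy)-3-methoxyphenyl]methoxy}-4,5,6-trimethoxyphenyl)-2-bromoethan-1-one | COc1cc(COc2cc(OC)c(OC)c(OC)c2C(=O)CBr)ccc1OCc1ccccc1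
F5 | step 5 | 3-methoxy-4-[(triisopropylsilyl)oxy]benzaldehyde | COc1cc(C=O)ccc1O[Si](C(C)C)(C(C)C)C(C)C
F6 | step 5 | {3-methoxy-4-[(triisopropylsilyl)oxy]phenyl}methanol | COc1cc(CO)ccc1O[Si](C(C)C)(C(C)C)C(C)C
F7 | step 5 | 1-[2-({3-methoxy-4-[(triisopropylsilyl)oxy]phenyl}methoxy)-4,5,6-trimethoxyphenyl]ethan-1-one | COc1cc(COc2cc(OC)c(OC)c(OC)c2C(C)=O)ccc1O[Si](C(C)C)(C(C)C)C(C)C
F8 | step 5 | lithium enolate of F7 | COc1cc(COc2cc(OC)c(OC)c(OC)c2C(=C)[O-])ccc1O[Si](C(C)C)(C(C)C)C(C)C.[Li+]
F9 | step 5 | 4,4,4-trifluoro-1-[2-({3-methoxy-4-[(triisopropylsilyl)oxy]phenyl}methoxy)-4,5,6-trimethoxyphenyl]butane-1,3-dione | COc1cc(COc2cc(OC)c(OC)c(OC)c2C(=O)CC(=O)C(F)(F)F)ccc1O[Si](C(C)C)(C(C)C)C(C)C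
F10 | step 5 | 2-diazo-1-[2-({3-methoxy-4-[(triisopropylsilyl)oxy]phenyl}methoxy)-4,5,6-trimethoxyphenyl]ethan-1-one | COc1cc(COc2cc(OC)c(OC)c(OC)c2C(=O)C=[N+]=[N-])ccc1O[Si](C(C)C)(C(C)C)C(C)C
F11 | step 5 | rhodium carbene from F10 ([Rh] stands for the Rh2(PTTL)4 unit) | COc1cc(COc2cc(OC)c(OC)c(OC)c2C(=O)C=[Rh])ccc1O[Si](C(C)C)(C(C)C)C(C)C
F12 | step 5 | (2S)-2-{3-methoxy-4-[(triisopropylsilyl)oxy]phenyl}-5,6,7-trimethoxy-2,3-dihydro-4H-chromen-4-one | COc1cc([C@@H]2CC(=O)c3c(cc(OC)c(OC)c3OC)O2)ccc1O[Si](C(C)C)(C(C)C)C(C)C
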